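(The earlier runs and the new flask stem from a simulated flask on assumed constants, noise included.)

3 questions stand over 4 flasks that differ in their capture agent, and each asks for one share: product over product plus trapped intermediate.

common to all: substrate 0.50 M

|  | coupling partner | capture agent | remark | time |
|---|---|---|---|---|
| violet | 0.60 M | 0.15 M | run made earlier |  |
| amber | 0.60 M | 1.7 M | run made earlier |  |
| Saturday's | 0.600 M | 0.120 M |  | 3.0 h |
| Monday's | 0.600 M | 0.250 M |  | 3.0 h |
| Friday's | 0.600 M | 0.500 M |  | 3.0 h |
| Sunday's | 0.600 M | 1.50 M |  | 3.0 h |

| run | time / min | product / % | trapped intermediate / % |
|---|---|---|---|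
| violet | 20.0 | 3 | 5 |
| violet | 40.0 | 6 | 2 |
| violet | 60.0 | 6 | 2 |
| violet | 80.0 | 7 | 0 |
| violet | 120 | 6 | 3 |
| amber | 8.00 | 0 | 1 |
| amber | 25.0 | 5 | 11 |
| amber | 40.0 | 3 | 15 |
| amber | 60.0 | 5 | 15 |
| amber | 90.0 | 5 | 21 |
| amber | 120 | 6 | 19 |

(each reading ± 2 percentage points)

* ranking by share of product in all that became product or trapped intermediate, from high to low, at 3.0 h (Saturday's / Monday's / Friday's / Sunday's)
* the share of product in all that became product or trapped intermediate of the flask you put first, at 3.0 h
* the share of product in all that became product or trapped intermediate of the flask you put last, at 3.0 h



- **First instants.** At 8.00 min the amber run shows 0% product and 1% trapped intermediate against a scatter of 2 percentage points, so we read both as starting from nothing.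
- **Middle.** We read both as exits from one unseen intermediate. At its last reading, amber's trapped intermediate has taken 5.59% of the capture agent charged. Amber's capture agent therefore stays close to its charge, so we treat capture as pseudo-first-order and take the split between the exits as steady.
- **The quantity.** We carry the even point, the amount of capture agent at which product and trapped intermediate form equally fast, reckoned as the charge times product over trapped intermediate. Amber's product readings sum to 24.0% and its trapped readings to 82.0%, which gives a reading of 0.498 M, with the scatter of those readings in it.
- **A weaker reading.** The violet run gives 0.350 M, but its last trapped reading is 3% against amber's 19%, with a scatter of 2 points on each, so we lean on amber.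
- **End.** The last product readings are 6% in violet and 6% in amber, and we assume the split holds until 3.0 h. Taking the capture agent at its charge, we reckon the share as the even point over the even point plus the capture agent.
- **Our reckoning.** We put Saturday's, with the least capture agent, first at 80.6%. We put Sunday's, with the most, last at 24.9%.
- **The forecast.** It reasoned from “one intermediate partitioning between going on to product and being captured” and gave Saturday's > Monday's > Friday's > Sunday's, with 80% (71% to 87%) and 24% (19% to 30%), slightly below ours.
- **The result.** The flasks give Saturday's > Monday's > Friday's > Sunday's, with 79.7% for Saturday's and 23.7% for Sunday's.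

    substrate + coupling partner → open intermediate (k = 7.30 × 10⁻⁴ M⁻¹ s⁻¹)
    open intermediate → decomposed reagent (k = 0.00383 s⁻¹)
    open intermediate + capture agent → trapped intermediate (k = 0.00103 M⁻¹ s⁻¹)
    open intermediate → product (k = 4.62 × 10⁻⁴ s⁻¹)

- **The neighbour.** Friday's, charged with 0.500 M of capture agent, lies close to our even point of 0.498 M and gives 48.5%. A further flask, like Sunday's but with 0.60 M of capture agent, reckons to 45.4% by the same rule. At 3.00 h that flask holds 8.28% product and 10.6% trapped intermediate, a share of 43.9%.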